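**Plan**
Retrosynthesis: the C2–aryl bond of the flavanone is cut first (aryl added to a chromone), then ring C (O1–C2 and C2–C3, back to an acetyl group), then the flavone C2–aryl bond (thioether/boronic acid coupling), then ring A at C4a–C5, and last the open chain (C4–C5 acylation, ether O–C alkylation).
Enabling feature: ring A of the flavanone is an acylphloroglucinol. Its oxygens on C5, C7 and C8a and its acyl carbon C4 map onto the C1, C3 and C5 carbonyls and C7 of a 3,5,7-triketo ester, and the C6 aryloxy group lies on chain carbon C2, alpha to the ester.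
Forward order: the chain is assembled, ring A is closed by Claisen cyclisation, the flavone is attached through the aryl bromide, ring C is closed as a chromone through the one ortho oxygen remote from the aryloxy group, the B ring is added, and the benzyl groups are removed.
Stereochemistry: the only stereocentre (C2, S) comes from a ligand-controlled palladium-catalysed conjugate arylation of the chromone in the last C–C bond formation; only a neutral hydrogenolysis follows.

Key step: step 4

Assumption: the facial sense of the palladium/pyridine-oxazoline arylation is taken to carry over from cyclic enones to the chromone, so the (R)-ligand is expected to give the 2S flavanone; with the opposite finding the (S)-ligand would be used.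

**Route**

Step 1
Reactants: 1 4-bromophenol; 2 methyl 2-chloro-3-oxobutanoate
Product: 3 methyl 2-(4-bromophenoxy)-3-oxobutanoate
Conditions: K2CO3, acetone, reflux
Reagents that add atoms: none
Why: Williamson ether synthesis by SN2 displacement of the doubly activated alpha-chloride with the phenoxide, the standard route to 2-aryloxyacetoacetates, places the ether oxygen on the carbon that becomes C6 of ring A.

Step 2
Reactants: 4 ethyl 2-(2-methyl-1,3-dioxolan-2-yl)acetate
Product: 5 N-methoxy-N-methyl-2-(2-methyl-1,3-dioxolan-2-yl)acetamide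
Conditions: MeNH(OMe)·HCl, i-PrMgCl, THF, −20 to 0 °C
Reagents that add atoms: N,O-dimethylhydroxylamine hydrochloride, CNOC.Cl
Why: Weinreb amide formation by aminolysis of the ester with the chloromagnesium amide should proceed cleanly because the dioxolane masks the ketone against enolisation and is inert to the Grignard base.

Step 3
Reactants: 3 methyl 2-(4-bromophenoxy)-3-oxobutanoate; 5 N-methoxy-N-methyl-2-(2-methyl-1,3-dioxolan-2-yl)acetamide
Product: 7 methyl 2-(4-bromophenoxy)-3,5,7-trioxooctanoate, via ketal diketo ester 6 (not isolated)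
Conditions: LiN(i-Pr)2 (2.1 equiv), THF, −78 to −20 °C; 5, −78 to 0 °C; then 2 M HCl, THF, rt
Reagents that add atoms: water, O
Why: Huckin–Weiler dianion acylation, in which the terminal carbanion of the beta-keto ester dianion attacks the Weinreb amide and the chelated tetrahedral intermediate prevents over-addition, followed by acetal hydrolysis in cold dilute acid that is too mild for pyranone formation; the amide base, unlike an alkyllithium, leaves the aryl bromide alone.

Step 4
Reactants: 7 methyl 2-(4-bromophenoxy)-3,5,7-trioxooctanoate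
Product: 8 1-[3-(4-bromophenoxy)-2,4,6-trihydroxyphenyl]ethanone
Conditions: Mg(OMe)2 (4 equiv), MeOH, rt to reflux; then 1 M HCl
Reagents that add atoms: none
Why: Mg(OMe)2 turns the triketo ester into a magnesium-chelated polyenolate in which C6, the carbon between the C5 and C7 carbonyls, is folded onto the ester carbonyl C1; C6 adds to C1, methoxide is expelled and the 2-acetylcyclohexane-1,3,5-trione enolises at once to the phloroglucinol, so the new bond is the ring A bond that becomes C4a–C5 of the flavanone. The closest known reaction is the biomimetic Claisen-type (Dieckmann) cyclisation of 3,5,7-triketo esters and of their pyranone forms to acylphloroglucinols under magnesium methoxide. Ring A closes by a 6-exo-trig acyl substitution, and no stereocentre arises. The selectivity required is Claisen closure over the aldol modes: addition of C2 to the C7 ketone, the orsellinate mode of the unsubstituted series, would make C2 quaternary here and cannot lead to an arene, so it stays reversible, while addition of C8 to C3 needs the least acidic terminal methyl group, which methoxide under chelation does not deprotonate. Since the ether oxygen already sits on chain carbon C2, it arrives between two ring hydroxyls without any substitution at a crowded arene, its inductive pull makes the ester a better acceptor, and the acetyl group appears on the carbon that later anchors ring C.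

Step 5
Reactants: 8 1-[3-(4-bromophenoxy)-2,4,6-trihydroxyphenyl]ethanone
Product: 9 1-[3-(4-bromophenoxy)-2-hydroxy-4,6-bis(methoxymethoxy)phenyl]ethanone
Conditions: MOMCl (2.2 equiv), i-Pr2NEt, CH2Cl2, 0 °C
Reagents that add atoms: chloromethyl methyl ether, COCCl
Why: Phenol O-alkylation (acetal protection) under amine base should take the para hydroxyl and the less hindered ortho hydroxyl, as in the standard bis-protection of phloroacetophenone, while the 2-hydroxyl, buttressed between acetyl and aryloxy groups and held in the hydrogen bond to the carbonyl, is expected to stay free.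

Step 6
Reactants: 9 1-[3-(4-bromophenoxy)-2-hydroxy-4,6-bis(methoxymethoxy)phenyl]ethanone
Product: 10 1-[2-(benzyloxy)-3-(4-bromophenoxy)-4,6-bis(methoxymethoxy)phenyl]ethanone
Conditions: BnBr, K2CO3, Bu4NI (cat.), DMF, 60 °C
Reagents that add atoms: benzyl bromide, BrCc1ccccc1
Why: Williamson benzylation under forcing carbonate conditions caps the remaining chelated phenol, which fixes the oxygen next to the aryloxy group as the later 5-oxygen and leaves only acid-labile groups on the other two.

Step 7
Reactants: 10 1-[2-(benzyloxy)-3-(4-bromophenoxy)-4,6-bis(methoxymethoxy)phenyl]ethanone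
Product: 11 {4-[3-acetyl-2-(benzyloxy)-4,6-bis(methoxymethoxy)phenoxy]phenyl}boronic acid
Conditions: B2(OH)4, Pd(OAc)2, XPhos, KOAc, EtOH, 80 °C
Reagents that add atoms: tetrahydroxydiboron, OB(O)B(O)O
Why: Miyaura borylation of the aryl bromide with tetrahydroxydiboron gives the free boronic acid that the base-free thioether coupling requires, and the ketone, acetals and benzyl ether are inert to acetate and the palladium catalyst.

Step 8
Reactants: 12 1-[2,4-bis(benzyloxy)-6-hydroxyphenyl]ethanone
Product: 13 5,7-bis(benzyloxy)-4-hydroxy-2H-chromene-2-thione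
Conditions: CS2, KOt-Bu, THF, 0 °C to rt; then 1 M HCl
Reagents that add atoms: carbon disulfide, S=C=S
Why: Dithiocarboxylation of the methyl ketone enolate with CS2 and cyclisation of the phenoxide onto the dithioacid with loss of hydrogen sulfide is the usual entry to 4-hydroxy-2-thiocoumarins from 2-hydroxyacetophenones.

Step 9
Reactants: 13 5,7-bis(benzyloxy)-4-hydroxy-2H-chromene-2-thione
Product: 14 5,7-bis(benzyloxy)-2-(methylsulfanyl)-4H-chromen-4-one
Conditions: MeI, K2CO3, acetone, rt
Reagents that add atoms: iodomethane, CI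
Why: S-alkylation of the ambident thione anion at its soft sulfur gives the 2-(methylsulfanyl)chromone, a vinylogous thioester ready for C–S activation.

Step 10
Reactants: 11 {4-[3-acetyl-2-(benzyloxy)-4,6-bis(methoxymethoxy)phenoxy]phenyl}boronic acid; 14 5,7-bis(benzyloxy)-2-(methylsulfanyl)-4H-chromen-4-one
Product: 15 2-{4-[3-acetyl-2-(benzyloxy)-4,6-bis(methoxymethoxy)phenoxy]phenyl}-5,7-bis(benzyloxy)-4H-chromen-4-one
Conditions: Pd2(dba)3, tri(2-furyl)phosphine, copper thiophene-2-carboxylate Cu(O2CC4H3S) (1.5 equiv), THF, 50 °C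
Reagents that add atoms: none
Why: Liebeskind–Srogl coupling, in which zerovalent palladium inserts into the C–S bond of the vinylogous thioester and the copper carboxylate scavenges the thiolate and mediates base-free transmetalation of the boronic acid, forms the flavone C2–aryl bond without touching the methyl ketone.

Step 11
Reactants: 15 2-{4-[3-acetyl-2-(benzyloxy)-4,6-bis(methoxymethoxy)phenoxy]phenyl}-5,7-bis(benzyloxy)-4H-chromen-4-one
Product: 17 5-(benzyloxy)-6-{4-[5,7-bis(benzyloxy)-4-oxo-4H-chromen-2-yl]phenoxy}-7-hydroxy-4H-chromen-4-one, via enaminone 16 (not isolated)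
Conditions: Me2NCH(OMe)2, toluene, 110 °C; then conc. HCl, MeOH/CH2Cl2, 40 °C
Reagents that add atoms: N,N-dimethylformamide dimethyl acetal, COC(OC)N(C)C
Why: Condensation of the methyl ketone with the amide acetal gives the enaminone, and acid then cleaves both acetals so that the only free ortho phenol, the one remote from the aryloxy group, closes ring C by 6-endo addition–elimination of dimethylamine (the standard enaminone route to chromones), which fixes the aryloxy group at C6.

Step 12
Reactants: 17 5-(benzyloxy)-6-{4-[5,7-bis(benzyloxy)-4-oxo-4H-chromen-2-yl]phenoxy}-7-hydroxy-4H-chromen-4-one; 18 [4-(benzyloxy)phenyl]boronic acid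
Product: 19 (2S)-5-(benzyloxy)-2-[4-(benzyloxy)phenyl]-6-{4-[5,7-bis(benzyloxy)-4-oxo-4H-chromen-2-yl]phenoxy}-7-hydroxy-2,3-dihydro-4H-chromen-4-one
Conditions: Pd(OCOCF3)2 (5 mol %), (R)-t-BuPyOx (6 mol %), NH4PF6 (30 mol %), H2O (5 equiv), ClCH2CH2Cl, 60 °C
Reagents that add atoms: none
Why: Palladium-catalysed asymmetric conjugate addition of an arylboronic acid to a chromone, in which the aryl–palladium species bound to the pyridine-oxazoline adds to the enone face left open by the tert-butyl group and the palladium enolate is protonated without base, sets C2 as S with no route to epimerisation, while the 2-aryl-substituted flavone and the free phenol should not react in the acidic, base-free medium.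

Step 13
Reactants: 19 (2S)-5-(benzyloxy)-2-[4-(benzyloxy)phenyl]-6-{4-[5,7-bis(benzyloxy)-4-oxo-4H-chromen-2-yl]phenoxy}-7-hydroxy-2,3-dihydro-4H-chromen-4-one
Product: 20 (2S)-6-[4-(5,7-dihydroxy-4-oxo-4H-chromen-2-yl)phenoxy]-5,7-dihydroxy-2-(4-hydroxyphenyl)-2,3-dihydro-4H-chromen-4-one
Conditions: H2 (1 atm), Pd/C, THF/MeOH, rt
Reagents that add atoms: none
Why: Hydrogenolysis of the four aryl benzyl ethers under neutral conditions, stopped at the calculated uptake, should leave the flavone double bond, both ketones and the base-sensitive C2 stereocentre untouched.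

**Compound list**
1 | 4-bromophenol | Oc1ccc(Br)cc1 | starting material
2 | methyl 2-chloro-3-oxobutanoate | COC(=O)C(Cl)C(C)=O | starting material
3 | methyl 2-(4-bromophenoxy)-3-oxobutanoate | COC(=O)C(Oc1ccc(Br)cc1)C(C)=O | intermediate
4 | ethyl 2-(2-methyl-1,3-dioxolan-2-yl)acetate | CCOC(=O)CC1(C)OCCO1 | starting material
5 | N-methoxy-N-methyl-2-(2-methyl-1,3-dioxolan-2-yl)acetamide | CON(C)C(=O)CC1(C)OCCO1 | intermediate
6 | methyl 2-(4-bromophenoxy)-6-(2-methyl-1,3-dioxolan-2-yl)-3,5-dioxohexanoate | COC(=O)C(Oc1ccc(Br)cc1)C(=O)CC(=O)CC1(C)OCCO1 | intermediate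
7 | methyl 2-(4-bromophenoxy)-3,5,7-trioxooctanoate | COC(=O)C(Oc1ccc(Br)cc1)C(=O)CC(=O)CC(C)=O | intermediate
8 | 1-[3-(4-bromophenoxy)-2,4,6-trihydroxyphenyl]ethanone | CC(=O)c1c(O)cc(O)c(Oc2ccc(Br)cc2)c1O | intermediate
9 | 1-[3-(4-bromophenoxy)-2-hydroxy-4,6-bis(methoxymethoxy)phenyl]ethanone | CC(=O)c1c(OCOC)cc(OCOC)c(Oc2ccc(Br)cc2)c1O | intermediate
10 | 1-[2-(benzyloxy)-3-(4-bromophenoxy)-4,6-bis(methoxymethoxy)phenyl]ethanone | CC(=O)c1c(OCOC)cc(OCOC)c(Oc2ccc(Br)cc2)c1OCc1ccccc1 | intermediate
11 | {4-[3-acetyl-2-(benzyloxy)-4,6-bis(methoxymethoxy)phenoxy]phenyl}boronic acid | CC(=O)c1c(OCOC)cc(OCOC)c(Oc2ccc(B(O)O)cc2)c1OCc1ccccc1 | intermediate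
12 | 1-[2,4-bis(benzyloxy)-6-hydroxyphenyl]ethanone | CC(=O)c1c(O)cc(OCc2ccccc2)cc1OCc1ccccc1 | starting material
13 | 5,7-bis(benzyloxy)-4-hydroxy-2H-chromene-2-thione | S=c1cc(O)c2c(OCc3ccccc3)cc(OCc3ccccc3)cc2o1 | intermediate
14 | 5,7-bis(benzyloxy)-2-(methylsulfanyl)-4H-chromen-4-one | CSc1cc(=O)c2c(OCc3ccccc3)cc(OCc3ccccc3)cc2o1 | intermediate
15 | 2-{4-[3-acetyl-2-(benzyloxy)-4,6-bis(methoxymethoxy)phenoxy]phenyl}-5,7-bis(benzyloxy)-4H-chromen-4-one | CC(=O)c1c(OCOC)cc(OCOC)c(Oc2ccc(-c3cc(=O)c4c(OCc5ccccc5)cc(OCc5ccccc5)cc4o3)cc2)c1OCc1ccccc1 | intermediate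
16 | (2E)-1-[2-(benzyloxy)-3-{4-[5,7-bis(benzyloxy)-4-oxo-4H-chromen-2-yl]phenoxy}-4,6-bis(methoxymethoxy)phenyl]-3-(dimethylamino)prop-2-en-1-one | CN(C)/C=C/C(=O)c1c(OCOC)cc(OCOC)c(Oc2ccc(-c3cc(=O)c4c(OCc5ccccc5)cc(OCc5ccccc5)cc4o3)cc2)c1OCc1ccccc1 | intermediate
17 | 5-(benzyloxy)-6-{4-[5,7-bis(benzyloxy)-4-oxo-4H-chromen-2-yl]phenoxy}-7-hydroxy-4H-chromen-4-one | O=c1ccoc2cc(O)c(Oc3ccc(-c4cc(=O)c5c(OCc6ccccc6)cc(OCc6ccccc6)cc5o4)cc3)c(OCc3ccccc3)c12 | intermediate
18 | [4-(benzyloxy)phenyl]boronic acid | OB(O)c1ccc(OCc2ccccc2)cc1 | starting material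
19 | (2S)-5-(benzyloxy)-2-[4-(benzyloxy)phenyl]-6-{4-[5,7-bis(benzyloxy)-4-oxo-4H-chromen-2-yl]phenoxy}-7-hydroxy-2,3-dihydro-4H-chromen-4-one | O=C1C[C@@H](c2ccc(OCc3ccccc3)cc2)Oc2cc(O)c(Oc3ccc(-c4cc(=O)c5c(OCc6ccccc6)cc(OCc6ccccc6)cc5o4)cc3)c(OCc3ccccc3)c21 | intermediate
20 | (2S)-6-[4-(5,7-dihydroxy-4-oxo-4H-chromen-2-yl)phenoxy]-5,7-dihydroxy-2-(4-hydroxyphenyl)-2,3-dihydro-4H-chromen-4-one | O=C1C[C@@H](c2ccc(O)cc2)Oc2cc(O)c(Oc3ccc(-c4cc(=O)c5c(O)cc(O)cc5o4)cc3)c(O)c21 | target

**Step count**
Total steps: 13. Longest linear sequence: 10 steps (steps 1, 3, 4, 5, 6, 7, 10, 11, 12, 13).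

**Steps most likely to fail**

Step 4. The aryloxy group also acidifies the C2 hydrogen, so part of the substrate may rest as the C1–C3 enolate whose ester no longer accepts C6, and methanolysis of the diketone links could then outrun ring closure. The fallback sets out from compound 6, isolated by quenching step 3 with NH4Cl instead of acid. DBU in refluxing toluene should lactonise the C5 enol oxygen onto the ester to give 3-(4-bromophenoxy)-4-hydroxy-6-[(2-methyl-1,3-dioxolan-2-yl)methyl]-2H-pyran-2-one F1. Dilute HCl in THF would free the ketone to give 3-(4-bromophenoxy)-4-hydroxy-6-(2-oxopropyl)-2H-pyran-2-one F2. In this pyranone, C2 of the chain carries no hydrogen and the acyl group is a more electrophilic enol lactone. Mg(OMe)2 in methanol should convert it, by the known pyranone-to-acylphloroglucinol Claisen pathway, into compound 8, where the route is rejoined.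

Step 5. The second acetal may be installed without full discrimination between the two ortho hydroxyls, which would carry the wrong oxygen into ring C and scramble the 6- versus 8-aryloxy pattern. The fallback sets out from compound 8 and relies on steric bulk alone. Triisopropylsilyl chloride and imidazole in DMF should silylate only the para and the less hindered ortho hydroxyl, giving 1-[3-(4-bromophenoxy)-2-hydroxy-4,6-bis(triisopropylsilyloxy)phenyl]ethanone F3. A Mitsunobu etherification with benzyl alcohol, PPh3 and diisopropyl azodicarboxylate would cap the remaining phenol under neutral conditions, giving 1-[2-(benzyloxy)-3-(4-bromophenoxy)-4,6-bis(triisopropylsilyloxy)phenyl]ethanone F4. Bu4NF buffered with acetic acid would then give 1-[2-(benzyloxy)-3-(4-bromophenoxy)-4,6-dihydroxyphenyl]ethanone F5. MOMCl with NaH in DMF would return the sequence to compound 10.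

Step 12. Insertion of the electron-rich, 5,6,7-trisubstituted chromone into the aryl–palladium bond may be slow, with protodeboronation of the boronic acid taking over, or the facial selectivity may erode. The fallback sets out from compound 15 and forms the C2–O1 bond instead of the C2–aryl bond. A Claisen–Schmidt condensation with 4-(benzyloxy)benzaldehyde (KOH, EtOH/THF, rt) should give (2E)-1-[2-(benzyloxy)-3-{4-[5,7-bis(benzyloxy)-4-oxo-4H-chromen-2-yl]phenoxy}-4,6-bis(methoxymethoxy)phenyl]-3-[4-(benzyloxy)phenyl]prop-2-en-1-one F6. HCl in MeOH/THF would remove both acetals to give (2E)-1-[2-(benzyloxy)-3-{4-[5,7-bis(benzyloxy)-4-oxo-4H-chromen-2-yl]phenoxy}-4,6-dihydroxyphenyl]-3-[4-(benzyloxy)phenyl]prop-2-en-1-one F7. A cinchona-alkaloid-derived bifunctional thiourea (the pseudoenantiomer giving the 2S sense) would then catalyse the intramolecular oxa-Michael addition of the only free ortho phenol, returning the sequence to compound 19.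

Further compounds
F1 | step 4 | 3-(4-bromophenoxy)-4-hydroxy-6-[(2-methyl-1,3-dioxolan-2-yl)methyl]-2H-pyran-2-one | O=c1oc(CC2(C)OCCO2)cc(O)c1Oc1ccc(Br)cc1
F2 | step 4 | 3-(4-bromophenoxy)-4-hydroxy-6-(2-oxopropyl)-2H-pyran-2-one | CC(=O)Cc1cc(O)c(Oc2ccc(Br)cc2)c(=O)o1
F3 | step 5 | 1-[3-(4-bromophenoxy)-2-hydroxy-4,6-bis(triisopropylsilyloxy)phenyl]ethanone | CC(=O)c1c(O[Si](C(C)C)(C(C)C)C(C)C)cc(O[Si](C(C)C)(C(C)C)C(C)C)c(Oc2ccc(Br)cc2)c1O
F4 | step 5 | 1-[2-(benzyloxy)-3-(4-bromophenoxy)-4,6-bis(triisopropylsilyloxy)phenyl]ethanone | CC(=O)c1c(O[Si](C(C)C)(C(C)C)C(C)C)cc(O[Si](C(C)C)(C(C)C)C(C)C)c(Oc2ccc(Br)cc2)c1OCc1ccccc1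
F5 | step 5 | 1-[2-(benzyloxy)-3-(4-bromophenoxy)-4,6-dihydroxyphenyl]ethanone | CC(=O)c1c(O)cc(O)c(Oc2ccc(Br)cc2)c1OCc1ccccc1
F6 | step 12 | (2E)-1-[2-(benzyloxy)-3-{4-[5,7-bis(benzyloxy)-4-oxo-4H-chromen-2-yl]phenoxy}-4,6-bis(methoxymethoxy)phenyl]-3-[4-(benzyloxy)phenyl]prop-2-en-1-one | O=C(/C=C/c1ccc(OCc2ccccc2)cc1)c1c(OCOC)cc(OCOC)c(Oc2ccc(-c3cc(=O)c4c(OCc5ccccc5)cc(OCc5ccccc5)cc4o3)cc2)c1OCc1ccccc1
F7 | step 12 | (2E)-1-[2-(benzyloxy)-3-{4-[5,7-bis(benzyloxy)-4-oxo-4H-chromen-2-yl]phenoxy}-4,6-dihydroxyphenyl]-3-[4-(benzyloxy)phenyl]prop-2-en-1-one | O=C(/C=C/c1ccc(OCc2ccccc2)cc1)c1c(O)cc(O)c(Oc2ccc(-c3cc(=O)c4c(OCc5ccccc5)cc(OCc5ccccc5)cc4o3)cc2)c1OCc1ccccc1
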